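## The problem

Target 14, (2R,3S)-2-(14-carboxytetradecyl)-4-methylidene-5-oxooxolane-3-carboxylic acid, has one ring, a γ-lactone. For the discussion its atoms are numbered O1, C2 (carbonyl), C3 (exocyclic methylene), C4 (CO2H, S) and C5 (R, bearing a chain of fourteen methylenes that ends in a second carboxyl); systematic names use oxolane numbering, where these atoms are O1, C5, C4, C3 and C2. No ring fusion has to be built. The task is to place three oxygenated carbons (C2, the C4 carboxyl and the C5–O carbon) side by side at one end of a long hydrocarbon chain and to keep the two chain ends distinguishable. The two stereocentres are adjacent and trans. C5 is a carbinol carbon and is fixed once formed, whereas C4 is α to a carboxyl and can epimerise. C4 can therefore be set first and used to control C5, but an error at C5 cannot be repaired through C4, because that would give the enantiomer. The α-methylene lactone is a Michael acceptor that migrates into the ring under base or heat, so it must be made last, and the remote carboxyl must stay masked while the ring end is worked on. The enabling feature is seen when the methylene carbon is removed and the O1–C5 bond is opened. What remains is a 2-alkylsuccinic acid in which C5 is an ordinary methylene, β to the C4 carboxyl and γ to the C2 carboxyl, so the same molecule carries a directing group for metalation at C5 and the oxygen that must end up on it.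

## Retrosynthesis

**14 ⇒ 11 (through 12 and 13).** The exocyclic C3=CH2 bond is cut first, since the methylene lactone tolerates none of the other operations. The carbon is taken back to formaldehyde through the Mannich base 13 and the C3-carboxylated lactone 12. Direct enolate methylenation of a lactone carrying two free acids is the neighbouring option, but it needs a polyanion (it is kept as a fallback). Carboxylation through a magnesium chelate works on the free acids and activates only C3. The precursor 11 is the saturated trans lactone diacid, stable to acid and heat. The forward sequence must functionalise C3 alone and leave C4 and C5 as they are.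

**11 ⇒ 10.** No skeletal bond is cut; the chain carboxyl is returned to its methyl ester. The ester is already present in the commercial half-ester 1, where it distinguishes the two ends of the C16 chain. It is a poor ligand for palladium and is removed in aqueous acid, conditions under which a γ-lactone simply re-closes.

**10 ⇒ 9.** The O1–C5 bond is cut. Cutting C4–C5 (aldol logic) or C3–C4 (conjugate-addition logic) would each require two stereocentres to be set together with an auxiliary or a chiral butenolide. Cutting O1–C5 removes the ring and the C5 stereocentre at once and leaves diacid 9 with one stereocentre and no oxygen on the chain. The forward reaction must oxidise one specific methylene among sixteen, choose one of its two hydrogens under the influence of C4, and leave C4 untouched. To help this, the substrate is the free succinic acid (both the directing and the ring-closing carboxylate available) with the remote carboxyl kept as an ester so that only one end can chelate the metal.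

**9 ⇒ 8.** Unsaturation is introduced between C4 and C5. The single stereocentre of 9 then becomes a question of which ligand antipode is used in an asymmetric hydrogenation of the (E)-alkylidenesuccinic acid 8. The free CH2CO2H arm is the chelating group this reaction type needs, so no protecting group has to be added or removed.

**8 ⇒ 3 + 4 + 5.** The C4=C5 double bond is cut by Wittig logic. Maleic anhydride 4 supplies C2, C3, C4 and the C4 carboxyl at their final oxidation levels; triphenylphosphine 5 turns it into ylide 6; aldehyde 3 supplies C5 and the chain. The olefination gives anhydride 7, which water opens to 8. A Stobbe-type condensation would give the same skeleton but with one carboxyl esterified, which could not be told apart from the chain ester.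

**3 ⇒ 2 ⇒ 1.** Only oxidation levels change: aldehyde 3 comes from alcohol 2, and 2 from chemoselective reduction of the free acid of half-ester 1.

## Roads not taken

**Alternative 1:** The carboxyl carbon on C4 and the methylene carbon on C3 are both disconnected, leaving butenolide A1, tert-butyl 15-[(2R)-5-oxo-2,5-dihydrofuran-2-yl]pentadecanoate. In the forward step LiC(SMe)3 adds to C4 from the face opposite the C5 chain, and the lactone enolate is trapped at C3 by dimethylmethyleneiminium iodide. This gives A2, tert-butyl 15-[(2R,3S,4R)-4-[(dimethylamino)methyl]-5-oxo-3-[tris(methylsulfanyl)methyl]oxolan-2-yl]pentadecanoate, in one flask; two C–C bonds form and no ring closes.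
- Merits: the trans relation of C4 and C5 follows from a well-established facial bias of 5-substituted butenolides, and the aminomethyl group is already the latent methylene.
- Weak points: A1 must be made enantiopure in several steps, since its only stereocentre is the oxygenated C5. The trithioorthoester must later be unmasked to the acid with HgCl2/HgO in the presence of an amine or a methylene lactone. The tert-butyl ester has to be cleaved at the end. The count would be about ten steps or more.
- Comparison: on diastereocontrol this road is the safer one, because the chosen plan rests its C5 configuration on an untested palladacycle preference. The chosen plan sets against this eight steps, a C4 carboxyl that is never masked, no stoichiometric heavy metal, and a single stereocentre bought by catalytic hydrogenation.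

**Alternative 2:** The lactone carbonyl is excised as carbon monoxide (O1–C2 and C2–C3), leaving the anti homopropargylic alcohol A3, tert-butyl (16R,17R)-17-({[tert-butyl(dimethyl)silyl]oxy}methyl)-16-hydroxynonadec-18-ynoate. Forward, PdCl2, PPh3 and SnCl2 under CO (divalent palladium) convert the hydroxyl into an alkoxycarbonylpalladium unit that adds across the alkyne; protonolysis releases A4, tert-butyl 15-[(2R,3R)-3-({[tert-butyl(dimethyl)silyl]oxy}methyl)-4-methylidene-5-oxooxolan-2-yl]pentadecanoate.
- Merits: the α-methylene lactone is made directly under neutral conditions, and both stereocentres of A3 can come from one reagent-controlled anti-selective allenylmetal addition.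
- Weak points: C4 carries a protected CH2OH. After ring closure it must be desilylated and oxidised by two levels next to a Michael acceptor, passing through an aldehyde whose C4–H is both allylic and α to a carbonyl, which invites epimerisation and double-bond migration. A chiral propargylic reagent must be prepared and CO handled. The count would be about nine or ten steps.
- Comparison: for forming the methylene lactone this road is better than steps 7 and 8 of the chosen plan, and its stereochemistry has firmer precedent. The chosen plan answers with C4 at the acid level throughout, no oxidation once the ring exists, commodity starting materials and fewer steps.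

**Alternative 3:** The C3–C4 bond is cut, leaving the epoxy propargyl ether A5, tert-butyl (16R)-16-(oxiran-2-yl)-16-(prop-2-yn-1-yloxy)hexadecanoate. Forward, Cp2TiCl (trivalent titanium, from Cp2TiCl2 and zinc dust) opens the epoxide to a β-titanoxy radical at C4, which closes 5-exo-dig onto the alkyne. This gives A6, tert-butyl 15-[(2R,3R)-3-(hydroxymethyl)-4-methylideneoxolan-2-yl]pentadecanoate.
- Merits: the conditions are mild, the ring and exocyclic alkene form in one step, and the chain on C5 is expected to steer the hydroxymethyl group trans.
- Weak points: A6 is two oxidations short. The ring CH2 next to oxygen must become the lactone carbonyl by allylic oxidation with a CrO3-based reagent, and CH2OH must become CO2H, both in the presence of the alkene. Titanium is stoichiometric, and A5 needs several steps including an asymmetric epoxidation. The count would exceed ten steps.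
- Comparison: the radical closure is dependable and its trans preference is better founded than the palladacycle argument. The chosen plan is shorter and has every carbon at its final oxidation level after the key step.

Key step: step 5

Assumption: the (S,S) antipode of Et-DuPhos is taken to deliver the (R)-diacid 9, by analogy with the sense observed for β-substituted itaconates; if the sense proves opposite, the (R,R) ligand is used and nothing else changes.

## Route

Step 1
Reactants: 1 16-methoxy-16-oxohexadecanoic acid (hexadecanedioic acid monomethyl ester)
Product: 2 methyl 16-hydroxyhexadecanoate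
Conditions: BH3·SMe2 (1.2 equiv), THF, 0 °C → rt; MeOH quench, aqueous work-up
Reagents that add atoms: none
Why: Chemoselective borane reduction; the free acid is reduced through its acyloxyborane much faster than the methyl ester reacts, so only one chain end is changed.

Step 2
Reactants: 2 methyl 16-hydroxyhexadecanoate
Product: 3 methyl 16-oxohexadecanoate
Conditions: TEMPO (2,2,6,6-tetramethylpiperidin-1-oxyl, 10 mol%), PhI(OAc)2 (1.1 equiv), CH2Cl2, rt
Reagents that add atoms: none
Why: Nitroxyl-catalysed alcohol oxidation with PhI(OAc)2 as terminal oxidant stops at the aldehyde in the absence of water and does not touch the ester.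

Step 3
Reactants: 3 methyl 16-oxohexadecanoate; 4 maleic anhydride (furan-2,5-dione); 5 triphenylphosphine
Product: 8 (2E)-2-(16-methoxy-16-oxohexadecylidene)butanedioic acid, via phosphorus ylide 6 (not isolated), via alkylidenesuccinic anhydride 7 (not isolated)
Conditions: 4, 5, THF, rt; then 3, reflux; then H2O, 50 °C; diacid separated from Ph3PO by NaHCO3 extraction and acidification
Reagents that add atoms: water, O
Why: Triphenylphosphine adds to maleic anhydride and tautomerises to the stabilised ylide 6, whose Wittig olefination with the aliphatic aldehyde should give the (E)-alkylidene anhydride 7 with the chain turned away from the ring carbonyl. Water then opens the anhydride under conditions that leave the methyl ester intact.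

Step 4
Reactants: 8 (2E)-2-(16-methoxy-16-oxohexadecylidene)butanedioic acid
Product: 9 (2R)-2-(16-methoxy-16-oxohexadecyl)butanedioic acid
Conditions: H2 (5 bar), [Rh(cod)((S,S)-Et-DuPhos)]BF4 (1 mol%), Et3N (10 mol%), MeOH, rt
Reagents that add atoms: none
Why: Asymmetric hydrogenation of a β-substituted itaconic acid; the alkene and the CH2CO2− arm chelate monovalent rhodium, and the chiral bisphospholane lets hydrogen reach C4 from one face only, which sets the R centre. The E geometry places the chain cis to the chelating arm, the arrangement this catalyst class handles best, and the ester is inert.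

Step 5
Reactants: 9 (2R)-2-(16-methoxy-16-oxohexadecyl)butanedioic acid
Product: 10 (2R,3S)-2-(15-methoxy-15-oxopentadecyl)-5-oxooxolane-3-carboxylic acid
Conditions: Pd(OAc)2 (10 mol%), bidentate quinoline–pyridone N,N-ligand (12 mol%), NaOAc (0.5 equiv), aq. tBuOOH (2 equiv), (CF3)2CHOH, 60 °C
Reagents that add atoms: none
Why: The C4 carboxylate binds divalent palladium and, with the pyridonate oxygen of the ligand as internal base, one C5–H bond is cleaved by concerted metalation–deprotonation to give a five-membered palladacycle (Pd, O, carboxyl C, C4, C5). tBuOOH oxidises this to an alkyl complex of tetravalent palladium, and the free C2 carboxylate displaces the metal from C5 from the rear (SN2-type C–O reductive elimination with inversion), which closes the γ-lactone in the 5-exo-tet mode and returns divalent palladium. The closest known reaction type is the palladium-catalysed, carboxylate-directed methylene C(sp3)–H lactonization of aliphatic dicarboxylic acids with a peroxide oxidant; the only untested element here is a stereocentre next to the reacting methylene. The new stereocentre C5 is controlled by C4: in the palladacycle the chain on C5 avoids the CH2CO2H arm on C4 (trans-disubstituted metallacycle), and inversion at C5 then leaves the chain trans to the C4 carboxyl in the lactone. The other conceivable course, a six-membered palladacycle through the C2 carboxylate with chain and C4 carboxyl trans followed by C–O reductive elimination with retention, leads to the same trans isomer, so the outcome does not depend on which carboxylate directs. Site selectivity is needed against C3–H (also β, but α to a carboxyl and a poor partner for electrophilic palladation), the tertiary C4–H and the remote chain methylenes; it rests on the preference for the five-membered palladacycle, reinforced by the ligand, and on the methyl ester being too weak a donor to direct at its own end. The configuration at C4 should survive because its hydrogen lies inside the palladacycle, where it cannot become syn-coplanar with the C5–Pd bond, and because fast oxidation by the peroxide competes with β-hydride elimination.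

Step 6
Reactants: 10 (2R,3S)-2-(15-methoxy-15-oxopentadecyl)-5-oxooxolane-3-carboxylic acid
Product: 11 (2R,3S)-2-(14-carboxytetradecyl)-5-oxooxolane-3-carboxylic acid
Conditions: 6 M aq. HCl, 1,4-dioxane, 90 °C
Reagents that add atoms: water, O
Why: Acid-catalysed ester hydrolysis by acyl–oxygen cleavage; the γ-lactone is the stable form in aqueous acid and re-closes on concentration, C5 is never ionised, and the trans arrangement at C4 is the favoured one, so both centres should be kept.

Step 7
Reactants: 11 (2R,3S)-2-(14-carboxytetradecyl)-5-oxooxolane-3-carboxylic acid
Product: 12 (2R,3S)-2-(14-carboxytetradecyl)-5-oxooxolane-3,4-dicarboxylic acid (C4 epimers in oxolane numbering, used crude)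
Conditions: MeOMgOCO2Me (2 M in DMF, excess), 130 °C; then cold aq. HCl
Reagents that add atoms: methyl methoxymagnesium carbonate, COC(=O)O[Mg]OC
Why: Carboxylation with methyl methoxymagnesium carbonate; the lactone α-carbon is deprotonated and trapped by CO2 as a magnesium chelate between the lactone carbonyl and the new carboxylate, which pulls the equilibrium over. The α-positions of the two carboxylates are not acidic enough to react, and the new centre needs no control because step 8 destroys it.

Step 8
Reactants: 12 (2R,3S)-2-(14-carboxytetradecyl)-5-oxooxolane-3,4-dicarboxylic acid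
Product: 14 (2R,3S)-2-(14-carboxytetradecyl)-4-methylidene-5-oxooxolane-3-carboxylic acid, via Mannich base 13 (not isolated)
Conditions: aq. CH2O (37%), Et2NH, NaOAc, AcOH, rt → 60 °C
Reagents that add atoms: formaldehyde, C=O
Why: Decarboxylative Mannich methylenation; the malonic-type half acid adds to the iminium ion from formaldehyde and diethylamine to give 13, which loses CO2 and diethylamine in one fragmentation to leave the exocyclic alkene. The buffered acidic medium is chosen to avoid migration of the double bond into the ring.

## Compound list

1 | 16-methoxy-16-oxohexadecanoic acid (hexadecanedioic acid monomethyl ester) | COC(=O)CCCCCCCCCCCCCCC(=O)O | starting material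
2 | methyl 16-hydroxyhexadecanoate | COC(=O)CCCCCCCCCCCCCCCO | intermediate
3 | methyl 16-oxohexadecanoate | COC(=O)CCCCCCCCCCCCCCC=O | intermediate
4 | maleic anhydride (furan-2,5-dione) | O=C1C=CC(=O)O1 | starting material
5 | triphenylphosphine | c1ccc(cc1)P(c1ccccc1)c1ccccc1 | starting material
6 | 3-(triphenyl-λ5-phosphanylidene)oxolane-2,5-dione | O=C1CC(=P(c2ccccc2)(c2ccccc2)c2ccccc2)C(=O)O1 | intermediate (not isolated)
7 | methyl (16E)-16-(2,5-dioxooxolan-3-ylidene)hexadecanoate | COC(=O)CCCCCCCCCCCCCC/C=C1\CC(=O)OC1=O | intermediate (not isolated)
8 | (2E)-2-(16-methoxy-16-oxohexadecylidene)butanedioic acid | COC(=O)CCCCCCCCCCCCCC/C=C(\CC(=O)O)C(=O)O | intermediate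
9 | (2R)-2-(16-methoxy-16-oxohexadecyl)butanedioic acid | COC(=O)CCCCCCCCCCCCCCC[C@H](CC(=O)O)C(=O)O | intermediate
10 | (2R,3S)-2-(15-methoxy-15-oxopentadecyl)-5-oxooxolane-3-carboxylic acid (trans) | C1C(=O)O[C@H](CCCCCCCCCCCCCCC(=O)OC)[C@H]1C(=O)O | intermediate
11 | (2R,3S)-2-(14-carboxytetradecyl)-5-oxooxolane-3-carboxylic acid | C1C(=O)O[C@H](CCCCCCCCCCCCCCC(=O)O)[C@H]1C(=O)O | intermediate
12 | (2R,3S)-2-(14-carboxytetradecyl)-5-oxooxolane-3,4-dicarboxylic acid (C4 epimers) | OC(=O)C1C(=O)O[C@H](CCCCCCCCCCCCCCC(=O)O)[C@H]1C(=O)O | intermediate
13 | (2R,3S)-2-(14-carboxytetradecyl)-4-[(diethylamino)methyl]-5-oxooxolane-3,4-dicarboxylic acid (C4 epimers) | CCN(CC)CC1(C(=O)O)C(=O)O[C@H](CCCCCCCCCCCCCCC(=O)O)[C@H]1C(=O)O | intermediate (not isolated)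
14 | (2R,3S)-2-(14-carboxytetradecyl)-4-methylidene-5-oxooxolane-3-carboxylic acid | C=C1C(=O)O[C@H](CCCCCCCCCCCCCCC(=O)O)[C@H]1C(=O)O | target

## Step count and risk

Total step count: 8. Longest linear sequence: 8 steps (1 to 14); compounds 4 and 5 enter in step 3.

**Step 5 (key step).** Three things can go wrong.
- β-Hydride elimination may overtake oxidation of the alkylpalladium. This would desaturate the chain or, after the carboxylate leaves the metal, run through C4 and erase its configuration.
- Discrimination between the two C5 hydrogens may be poor, or C–O formation may follow a course of mixed stereochemistry, giving cis lactone. This cannot be corrected at C4, since epimerisation there leads into the enantiomeric series.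
- Palladation may occur at C3 or at the γ-methylene instead of C5.

Fallback (sets out from 3, returns at 10): the ring oxygen is not introduced by C–H oxidation; the C4–C5 bond is made by an auxiliary-controlled aldol reaction and the ring closes by ordinary lactonization.
- The imide tert-butyl 4-[(4S)-4-benzyl-2-oxo-1,3-oxazolidin-3-yl]-4-oxobutanoate F1 is prepared from 4-tert-butoxy-4-oxobutanoic acid (pivaloyl chloride, Et3N, LiCl) and (4S)-4-benzyl-1,3-oxazolidin-2-one.
- F1 is converted into its boron enolate with Bu2BOTf and iPr2NEt in CH2Cl2 at −78 °C and added to 3. The Evans syn-aldol reaction should give 1-tert-butyl 19-methyl (3S,4R)-3-[(4S)-4-benzyl-2-oxo-1,3-oxazolidine-3-carbonyl]-4-hydroxynonadecanedioate F2.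
- CF3CO2H in CH2Cl2 removes the tert-butyl group and closes the ring to methyl 15-[(2R,3S)-3-[(4S)-4-benzyl-2-oxo-1,3-oxazolidine-3-carbonyl]-5-oxooxolan-2-yl]pentadecanoate F3; a syn aldol maps onto the trans lactone.
- LiOH/H2O2 in THF–water at 0 °C cleaves the imide and gives 10.

**Step 4.** Enantioface discrimination may be incomplete for a free diacid carrying a long lipophilic chain, and the double bond may migrate out of the alkylidene position before reduction. Any shortfall in enantiopurity is carried into 10 and cannot be upgraded by the key step.

Fallback (sets out from 3, returns at 9): C4 is set by auxiliary-controlled enolate alkylation.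
- Horner–Wadsworth–Emmons olefination of 3 (LiCl, iPr2NEt, MeCN) with (4S)-4-benzyl-3-[(diethoxyphosphoryl)acetyl]-1,3-oxazolidin-2-one F4 (from the bromoacetyl imide and P(OEt)3 by Arbuzov reaction) gives methyl (16E)-18-[(4S)-4-benzyl-2-oxo-1,3-oxazolidin-3-yl]-18-oxooctadec-16-enoate F5.
- Hydrogenation over Pd/C in EtOAc gives methyl 18-[(4S)-4-benzyl-2-oxo-1,3-oxazolidin-3-yl]-18-oxooctadecanoate F6.
- The sodium enolate (NaN(SiMe3)2, THF, −78 °C) is alkylated by tert-butyl bromoacetate on the face away from the benzyl group, giving 1-tert-butyl 19-methyl (3R)-3-[(4S)-4-benzyl-2-oxo-1,3-oxazolidine-3-carbonyl]nonadecanedioate F7.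
- LiOH/H2O2 at 0 °C releases (2R)-2-(2-tert-butoxy-2-oxoethyl)-18-methoxy-18-oxooctadecanoic acid F8, and CF3CO2H in CH2Cl2 removes the tert-butyl group to give 9.

**Step 7.** The bis-magnesium carboxylate of 11 may aggregate or precipitate in hot DMF, so carboxylation stays incomplete. The product may also lose CO2 again during acidic work-up, and long heating may equilibrate C4.

Fallback (sets out from 11, returns at 14, bypassing step 8): the methylene carbon is introduced by an enolate Mannich reaction.
- 11 is converted into its trilithium salt (two carboxylates and the lactone enolate) with LiN(SiMe3)2 (3.3 equiv) in THF/DMPU at −78 °C and treated with dimethylmethyleneiminium iodide. This gives (2R,3S)-2-(14-carboxytetradecyl)-4-[(dimethylamino)methyl]-5-oxooxolane-3-carboxylic acid F9.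
- Methylation of the amine with MeI in MeOH gives 1-[(4S,5R)-4-carboxy-5-(14-carboxytetradecyl)-2-oxooxolan-3-yl]-N,N,N-trimethylmethanaminium iodide F10.
- F10 eliminates trimethylamine on stirring with aqueous NaHCO3 to give 14.

**Step 3.** The stabilised ylide needs warming, and under these conditions self-condensation of the enolisable aldehyde may compete. Conversion may stall, and E/Z mixtures or double-bond migration during hydrolysis would lower the quality of the hydrogenation substrate.

Fallback (sets out from 3, returns at 8): the ylide is replaced by a phosphonate carbanion.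
- Di-tert-butyl 2-(diethoxyphosphoryl)butanedioate F11 is made from tert-butyl diethylphosphonoacetate, NaH and tert-butyl bromoacetate.
- F11 is deprotonated with NaH in THF at 0 °C and condensed with 3 (Horner–Wadsworth–Emmons) to give di-tert-butyl (2E)-2-(16-methoxy-16-oxohexadecylidene)butanedioate F12.
- CF3CO2H in CH2Cl2 removes both tert-butyl groups, leaves the methyl ester and gives 8.

## Further compounds

F1 | step 5 | tert-butyl 4-[(4S)-4-benzyl-2-oxo-1,3-oxazolidin-3-yl]-4-oxobutanoate | CC(C)(C)OC(=O)CCC(=O)N1[C@@H](Cc2ccccc2)COC1=O
F2 | step 5 | 1-tert-butyl 19-methyl (3S,4R)-3-[(4S)-4-benzyl-2-oxo-1,3-oxazolidine-3-carbonyl]-4-hydroxynonadecanedioate | O[C@H](CCCCCCCCCCCCCCC(=O)OC)[C@H](CC(=O)OC(C)(C)C)C(=O)N1[C@@H](Cc2ccccc2)COC1=O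
F3 | step 5 | methyl 15-[(2R,3S)-3-[(4S)-4-benzyl-2-oxo-1,3-oxazolidine-3-carbonyl]-5-oxooxolan-2-yl]pentadecanoate | C1C(=O)O[C@H](CCCCCCCCCCCCCCC(=O)OC)[C@H]1C(=O)N2[C@@H](Cc3ccccc3)COC2=O
F4 | step 4 | (4S)-4-benzyl-3-[(diethoxyphosphoryl)acetyl]-1,3-oxazolidin-2-one | CCOP(=O)(OCC)CC(=O)N1[C@@H](Cc2ccccc2)COC1=O
F5 | step 4 | methyl (16E)-18-[(4S)-4-benzyl-2-oxo-1,3-oxazolidin-3-yl]-18-oxooctadec-16-enoate | COC(=O)CCCCCCCCCCCCCC/C=C/C(=O)N1[C@@H](Cc2ccccc2)COC1=O
F6 | step 4 | methyl 18-[(4S)-4-benzyl-2-oxo-1,3-oxazolidin-3-yl]-18-oxooctadecanoate | COC(=O)CCCCCCCCCCCCCCCCC(=O)N1[C@@H](Cc2ccccc2)COC1=O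
F7 | step 4 | 1-tert-butyl 19-methyl (3R)-3-[(4S)-4-benzyl-2-oxo-1,3-oxazolidine-3-carbonyl]nonadecanedioate | COC(=O)CCCCCCCCCCCCCCC[C@H](CC(=O)OC(C)(C)C)C(=O)N1[C@@H](Cc2ccccc2)COC1=O
F8 | step 4 | (2R)-2-(2-tert-butoxy-2-oxoethyl)-18-methoxy-18-oxooctadecanoic acid | COC(=O)CCCCCCCCCCCCCCC[C@H](CC(=O)OC(C)(C)C)C(=O)O
F9 | step 7 | (2R,3S)-2-(14-carboxytetradecyl)-4-[(dimethylamino)methyl]-5-oxooxolane-3-carboxylic acid (C4 epimers) | CN(C)CC1C(=O)O[C@H](CCCCCCCCCCCCCCC(=O)O)[C@H]1C(=O)O
F10 | step 7 | 1-[(4S,5R)-4-carboxy-5-(14-carboxytetradecyl)-2-oxooxolan-3-yl]-N,N,N-trimethylmethanaminium iodide | C[N+](C)(C)CC1C(=O)O[C@H](CCCCCCCCCCCCCCC(=O)O)[C@H]1C(=O)O.[I-]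
F11 | step 3 | di-tert-butyl 2-(diethoxyphosphoryl)butanedioate | CCOP(=O)(OCC)C(CC(=O)OC(C)(C)C)C(=O)OC(C)(C)C
F12 | step 3 | di-tert-butyl (2E)-2-(16-methoxy-16-oxohexadecylidene)butanedioate | COC(=O)CCCCCCCCCCCCCC/C=C(\CC(=O)OC(C)(C)C)C(=O)OC(C)(C)C
A1 | alternative 1 | tert-butyl 15-[(2R)-5-oxo-2,5-dihydrofuran-2-yl]pentadecanoate | O=C1O[C@H](CCCCCCCCCCCCCCC(=O)OC(C)(C)C)C=C1
A2 | alternative 1 | tert-butyl 15-[(2R,3S,4R)-4-[(dimethylamino)methyl]-5-oxo-3-[tris(methylsulfanyl)methyl]oxolan-2-yl]pentadecanoate | CN(C)C[C@@H]1C(=O)O[C@H](CCCCCCCCCCCCCCC(=O)OC(C)(C)C)[C@H]1C(SC)(SC)SC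
A3 | alternative 2 | tert-butyl (16R,17R)-17-({[tert-butyl(dimethyl)silyl]oxy}methyl)-16-hydroxynonadec-18-ynoate | O[C@H](CCCCCCCCCCCCCCC(=O)OC(C)(C)C)[C@H](C#C)CO[Si](C)(C)C(C)(C)C
A4 | alternative 2 | tert-butyl 15-[(2R,3R)-3-({[tert-butyl(dimethyl)silyl]oxy}methyl)-4-methylidene-5-oxooxolan-2-yl]pentadecanoate | C=C1C(=O)O[C@H](CCCCCCCCCCCCCCC(=O)OC(C)(C)C)[C@H]1CO[Si](C)(C)C(C)(C)C
A5 | alternative 3 | tert-butyl (16R)-16-(oxiran-2-yl)-16-(prop-2-yn-1-yloxy)hexadecanoate | C#CCO[C@H](CCCCCCCCCCCCCCC(=O)OC(C)(C)C)C1CO1
A6 | alternative 3 | tert-butyl 15-[(2R,3R)-3-(hydroxymethyl)-4-methylideneoxolan-2-yl]pentadecanoate | C=C1CO[C@H](CCCCCCCCCCCCCCC(=O)OC(C)(C)C)[C@H]1CO
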